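**Retrosynthetic overview**
1. Target ⇐ C2 desilylation/acetylation, C6 anisoylation and a 6α‑OH‑directed epoxidation (C–O; oxirane formed last) of a 2α‑silyloxy‑dauc‑8‑ene‑4β,6α‑diol.
2. Seven‑membered ring ⇐ ring‑closing metathesis (C8=C9) of an allyl/methallyl cyclopentane; C4 carbinol ⇐ isopropyl addition to a cyclopentanone.
3. Cyclopentanone ⇐ methyl‑cuprate addition/anti‑aldol on (R)‑3‑allyl‑4‑silyloxycyclopentenone; C1, C5, C6 and C4 are all relayed from the C2–O stereocentre.
4. (R)‑4‑Hydroxycyclopentenone ⇐ catalytic asymmetric oxa‑Piancatelli rearrangement of furfuryl alcohol (new C–O/ring‑forming step that installs the controlling C2–O centre).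
5. Ring order: cyclopentenone (step 1) → cycloheptene (step 7) → oxirane (step 8).

Assumption: bicyclic compounds use daucane numbering (C1 = angular‑methyl carbon, C2–C4 = rest of the five‑membered ring with C4 bearing isopropyl, C5 = ring‑fusion CH, C6–C10 = seven‑membered ring, C8 methylated); α = face of H‑5, β = face of the C1 methyl.

**Step 1**
Reactants: 1 furfuryl alcohol
Product: 2 (R)-4-hydroxycyclopent-2-en-1-one
Conditions: confined chiral imidodiphosphorimidate Brønsted acid (IDPi, 5 mol %, enantiomer chosen for R), H2O (10 equiv), CHCl3, 60 °C, high dilution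
Reagents that add atoms: water, O
Why: Proposed new method: the strong chiral acid ionises 1 to the furfuryl oxocarbenium ion, water adds at furan C5 (this C–O bond becomes C2–O of the target), ring opening gives a 1,4‑dihydroxypentadienyl cation held by two OH···anion hydrogen bonds, and its conrotatory 4π closure is steered by the confined counter‑anion so that the single new stereocentre is formed as R; the closest known chemistry is the chiral‑phosphoric‑acid aza‑Piancatelli rearrangement, chiral‑acid Nazarov cyclisation and the racemic oxa‑Piancatelli rearrangement of 1 in hot water.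

**Step 2**
Reactants: 2 (R)-4-hydroxycyclopent-2-en-1-one
Product: 3 (R)-4-(tert-butyldimethylsilyloxy)cyclopent-2-en-1-one
Conditions: TBSCl, imidazole, CH2Cl2, 0 °C
Reagents that add atoms: tert-butyldimethylsilyl chloride, CC(C)(C)[Si](C)(C)Cl
Why: Standard silyl ether formation under imidazole conditions mild enough to avoid β‑elimination, leaving the stereocentre untouched.

**Step 3**
Reactants: 3 (R)-4-(tert-butyldimethylsilyloxy)cyclopent-2-en-1-one
Product: 5 (R)-3-allyl-4-(tert-butyldimethylsilyloxy)cyclopent-2-en-1-one, via silyl enol ether 4 (not isolated)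
Conditions: allylMgBr, CuBr·SMe2, TMSCl, THF, −78 °C; solvent exchange; then IBX·MPO, DMSO, rt
Reagents that add atoms: allylmagnesium bromide, C=CC[Mg]Br; chlorotrimethylsilane (in 4 only), C[Si](C)(C)Cl
Why: Copper‑mediated conjugate allylation with TMSCl trapping (anti to OTBS) followed by Saegusa‑type IBX dehydrogenation of the silyl enol ether restores the enone with allyl on C3, erasing the transient C3 centre and keeping C4.

**Step 4**
Reactants: 6 3-methylbut-3-en-1-ol
Product: 7 3-methylbut-3-enal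
Conditions: Dess–Martin periodinane, NaHCO3, CH2Cl2, 0 °C; solution used at once
Reagents that add atoms: none
Why: Buffered Dess–Martin oxidation gives the β,γ‑unsaturated aldehyde without base‑ or acid‑induced isomerisation to prenal.

**Step 5**
Reactants: 5 (R)-3-allyl-4-(tert-butyldimethylsilyloxy)cyclopent-2-en-1-one; 7 3-methylbut-3-enal
Product: 9 (2R,3S,4R)-3-allyl-4-(tert-butyldimethylsilyloxy)-2-[(1R)-1-hydroxy-3-methylbut-3-en-1-yl]-3-methylcyclopentan-1-one, via lithium enolate 8 (not isolated)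
Conditions: Me2CuLi (MeLi, CuI), Et2O, −40→−20 °C; then 7, THF, −78 °C; aq NH4Cl
Reagents that add atoms: lithium dimethylcuprate, [Li+].C[Cu-]C
Why: Noyori‑type three‑component coupling in which methyl adds trans to OTBS to set the quaternary C3 (daucane C1), and the regiodefined ring (E)‑enolate undergoes a Zimmerman–Traxler anti‑aldol on the face opposite allyl and OTBS, setting daucane C5 and the 1′R carbinol (daucane C6).

**Step 6**
Reactants: 9 (2R,3S,4R)-3-allyl-4-(tert-butyldimethylsilyloxy)-2-[(1R)-1-hydroxy-3-methylbut-3-en-1-yl]-3-methylcyclopentan-1-one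
Product: 10 (1S,2R,3S,4R)-3-allyl-4-(tert-butyldimethylsilyloxy)-2-[(1R)-1-hydroxy-3-methylbut-3-en-1-yl]-3-methyl-1-(propan-2-yl)cyclopentan-1-ol
Conditions: i-PrLi, CeCl3 (3.5 equiv), THF, −78 °C
Reagents that add atoms: isopropyllithium, [Li]C(C)C
Why: Non‑basic organocerium 1,2‑addition (suppressing enolisation, β‑elimination and retro‑aldol) should occur anti to the vicinal side chain, as hydride does in PGE→PGF2α reductions, giving the tertiary alcohol cis to that chain (daucane 4β‑OH).

**Step 7**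
Reactants: 10 (1S,2R,3S,4R)-3-allyl-4-(tert-butyldimethylsilyloxy)-2-[(1R)-1-hydroxy-3-methylbut-3-en-1-yl]-3-methyl-1-(propan-2-yl)cyclopentan-1-ol
Product: 11 (1S,2R,4S,5R,6R)-2α-(tert-butyldimethylsilyloxy)dauc-8-ene-4β,6α-diol
Conditions: Grubbs II (5 mol %), CH2Cl2 (5 mM), 40 °C
Reagents that add atoms: none
Why: Ring‑closing metathesis of the allyl and methallyl groups (trans on the cyclopentane) closes the trans‑fused cycloheptene with the trisubstituted C8=C9 alkene without touching any stereocentre.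

**Step 8**
Reactants: 11 (1S,2R,4S,5R,6R)-2α-(tert-butyldimethylsilyloxy)dauc-8-ene-4β,6α-diol
Product: 12 (1S,2R,4S,5R,6R,8S,9R)-2α-(tert-butyldimethylsilyloxy)-8α,9α-epoxydaucane-4β,6α-diol
Conditions: VO(acac)2 (5 mol %), t-BuOOH, 2,6-lutidine, CH2Cl2, 0 °C→rt
Reagents that add atoms: tert-butyl hydroperoxide, CC(C)(C)OO
Why: Vanadium‑catalysed homoallylic‑alcohol‑directed epoxidation delivers oxygen syn to the 6α‑OH, which is also the face away from the angular methyl, setting C8 and C9 as the α‑epoxide.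

**Step 9**
Reactants: 12 (1S,2R,4S,5R,6R,8S,9R)-2α-(tert-butyldimethylsilyloxy)-8α,9α-epoxydaucane-4β,6α-diol
Product: 13 (1S,2R,4S,5R,6R,8S,9R)-2α-(tert-butyldimethylsilyloxy)-8α,9α-epoxy-4β-hydroxydaucan-6α-yl 4-methoxybenzoate
Conditions: 4-methoxybenzoyl chloride, DMAP, Et3N, CH2Cl2, 0 °C→rt
Reagents that add atoms: 4-methoxybenzoyl chloride, COc1ccc(C(Cl)=O)cc1
Why: DMAP‑catalysed acylation takes the only secondary alcohol and leaves the tertiary 4‑OH and the epoxide intact.

**Step 10**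
Reactants: 13 (1S,2R,4S,5R,6R,8S,9R)-2α-(tert-butyldimethylsilyloxy)-8α,9α-epoxy-4β-hydroxydaucan-6α-yl 4-methoxybenzoate
Product: 15 (1S,2R,4S,5R,6R,8S,9R)-2α-acetoxy-8α,9α-epoxy-4β-hydroxydaucan-6α-yl 4-methoxybenzoate, via C2 alcohol 14 (not isolated)
Conditions: TBAF, THF, rt→40 °C; then Ac2O, DMAP, 0 °C→rt
Reagents that add atoms: acetic anhydride, CC(=O)OC(C)=O
Why: Fluoride desilylation followed in the same pot by DMAP acetylation esterifies the liberated secondary 2α‑OH while the tertiary 4β‑OH stays free, under non‑acidic conditions that spare the epoxide.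

**Compound list**
1 | furfuryl alcohol (furan-2-ylmethanol) | OCc1ccco1 | starting material
2 | (R)-4-hydroxycyclopent-2-en-1-one | O=C1C=C[C@H](O)C1 | intermediate
3 | (R)-4-(tert-butyldimethylsilyloxy)cyclopent-2-en-1-one | O=C1C=C[C@H](O[Si](C)(C)C(C)(C)C)C1 | intermediate
4 | (3R,4R)-3-allyl-4-(tert-butyldimethylsilyloxy)-1-(trimethylsilyloxy)cyclopent-1-ene (allyl trans to OTBS) | C[Si](C)(C)OC1=C[C@@H](CC=C)[C@H](O[Si](C)(C)C(C)(C)C)C1 | intermediate
5 | (R)-3-allyl-4-(tert-butyldimethylsilyloxy)cyclopent-2-en-1-one | O=C1C=C(CC=C)[C@H](O[Si](C)(C)C(C)(C)C)C1 | intermediate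
6 | 3-methylbut-3-en-1-ol | CC(=C)CCO | starting material
7 | 3-methylbut-3-enal | CC(=C)CC=O | intermediate
8 | lithium (3S,4R)-3-allyl-4-(tert-butyldimethylsilyloxy)-3-methylcyclopent-1-en-1-olate | [Li]OC1=C[C@](C)(CC=C)[C@H](O[Si](C)(C)C(C)(C)C)C1 | intermediate
9 | (2R,3S,4R)-3-allyl-4-(tert-butyldimethylsilyloxy)-2-[(1R)-1-hydroxy-3-methylbut-3-en-1-yl]-3-methylcyclopentan-1-one | O[C@H](CC(C)=C)[C@@H]1C(=O)C[C@@H](O[Si](C)(C)C(C)(C)C)[C@@]1(C)CC=C | intermediate
10 | (1S,2R,3S,4R)-3-allyl-4-(tert-butyldimethylsilyloxy)-2-[(1R)-1-hydroxy-3-methylbut-3-en-1-yl]-3-methyl-1-(propan-2-yl)cyclopentan-1-ol | O[C@H](CC(C)=C)[C@@H]1[C@@](O)(C(C)C)C[C@@H](O[Si](C)(C)C(C)(C)C)[C@@]1(C)CC=C | intermediate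
11 | (1S,2R,4S,5R,6R)-2α-(tert-butyldimethylsilyloxy)dauc-8-ene-4β,6α-diol (trans-fused, 1β-Me, 5α-H) | O[C@@H]2CC(C)=CC[C@]3(C)[C@H](O[Si](C)(C)C(C)(C)C)C[C@](O)(C(C)C)[C@@H]23 | intermediate
12 | (1S,2R,4S,5R,6R,8S,9R)-2α-(tert-butyldimethylsilyloxy)-8α,9α-epoxydaucane-4β,6α-diol | O[C@@H]2C[C@]3(C)O[C@@H]3C[C@]3(C)[C@H](O[Si](C)(C)C(C)(C)C)C[C@](O)(C(C)C)[C@@H]23 | intermediate
13 | (1S,2R,4S,5R,6R,8S,9R)-2α-(tert-butyldimethylsilyloxy)-8α,9α-epoxy-4β-hydroxydaucan-6α-yl 4-methoxybenzoate | COc1ccc(C(=O)O[C@@H]2C[C@]3(C)O[C@@H]3C[C@]3(C)[C@H](O[Si](C)(C)C(C)(C)C)C[C@](O)(C(C)C)[C@@H]23)cc1 | intermediate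
14 | (1S,2R,4S,5R,6R,8S,9R)-8α,9α-epoxy-2α,4β-dihydroxydaucan-6α-yl 4-methoxybenzoate | COc1ccc(C(=O)O[C@@H]2C[C@]3(C)O[C@@H]3C[C@]3(C)[C@H](O)C[C@](O)(C(C)C)[C@@H]23)cc1 | intermediate
15 | (1S,2R,4S,5R,6R,8S,9R)-2α-acetoxy-8α,9α-epoxy-4β-hydroxydaucan-6α-yl 4-methoxybenzoate (CNP0317703.1) | COc1ccc(C(=O)O[C@@H]2C[C@]3(C)O[C@@H]3C[C@]3(C)[C@H](OC(C)=O)C[C@](O)(C(C)C)[C@@H]23)cc1 | target

**Totals**
Total steps: 10. Longest linear sequence: 9 (steps 1–3 and 5–10, from furfuryl alcohol); step 4 is a one‑step side branch.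

**Three steps most likely to fail, with fallbacks**

Step 1 (the proposed new method) may give low enantioselectivity or polymerise furfuryl alcohol. The fallback uses known chemistry and sets out from 1. Uncatalysed oxa‑Piancatelli rearrangement in superheated water (200–240 °C, microwave or flow) gives racemic 4‑hydroxycyclopent‑2‑en‑1‑one F1. Lipase‑catalysed kinetic resolution with vinyl acetate then acylates the (R)‑enantiomer to (R)‑4‑acetoxycyclopent‑2‑en‑1‑one F2, which is separated from the unreacted (S)‑alcohol. Mild enzymatic hydrolysis of the acetate (lipase, pH 7 buffer) returns to the route at 2.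

Step 5 may fail because the basic lithium enolate deprotonates or isomerises the sensitive aldehyde 7. The fallback sets out from 5 and separates the two bond formations. Me2CuLi in the presence of TMSCl gives the isolable (3S,4R)‑3‑allyl‑4‑(tert‑butyldimethylsilyloxy)‑3‑methyl‑1‑(trimethylsilyloxy)cyclopent‑1‑ene F3. A base‑free TiCl4‑mediated Mukaiyama aldol of this silyl enol ether with 7 at −78 °C, with chromatographic selection of the 1′R isomer, returns to the route at 9.

Step 6 may give reduction, enolisation or the wrong face with the branched sp3 nucleophile. The fallback sets out from 9 and closes the ring first. Grubbs II metathesis gives the rigid bicyclic ketone 2α‑(tert‑butyldimethylsilyloxy)‑6α‑hydroxydauc‑8‑en‑4‑one F4. Addition of the smaller, β‑hydride‑free isopropenylcerium reagent (2‑propenylmagnesium bromide, CeCl3) to the α‑face gives 2α‑(tert‑butyldimethylsilyloxy)dauca‑8,11‑diene‑4β,6α‑diol F5. Selective hydrogenation of its 1,1‑disubstituted alkene with RhCl(PPh3)3/H2, which leaves the trisubstituted ring alkene, returns to the route at 11.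

**Further compounds**
F1 | step 1 | racemic 4-hydroxycyclopent-2-en-1-one | O=C1C=CC(O)C1
F2 | step 1 | (R)-4-acetoxycyclopent-2-en-1-one | O=C1C=C[C@H](OC(C)=O)C1
F3 | step 5 | (3S,4R)-3-allyl-4-(tert-butyldimethylsilyloxy)-3-methyl-1-(trimethylsilyloxy)cyclopent-1-ene | C[Si](C)(C)OC1=C[C@](C)(CC=C)[C@H](O[Si](C)(C)C(C)(C)C)C1
F4 | step 6 | (1S,2R,5R,6R)-2α-(tert-butyldimethylsilyloxy)-6α-hydroxydauc-8-en-4-one | O[C@@H]2CC(C)=CC[C@]3(C)[C@H](O[Si](C)(C)C(C)(C)C)CC(=O)[C@@H]23
F5 | step 6 | 2α-(tert-butyldimethylsilyloxy)dauca-8,11-diene-4β,6α-diol | O[C@@H]2CC(C)=CC[C@]3(C)[C@H](O[Si](C)(C)C(C)(C)C)C[C@](O)(C(C)=C)[C@@H]23
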